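**Retrosynthetic overview**
- Target ⇒ anti-SN2′ methylation of a C11 allylic picolinate (sets C13 and the E-alkene) ⇒ bis-allylic carbinol ⇒ (E)-γ,γ-disubstituted allylboronate (right half) + (E)-enal (left half); this allylboration makes the C10–C11 bond and sets C10.
- Allylboronate ⇐ ring-bearing terminal alkyne (carboalumination, Matteson homologation); enal ⇐ acyclic dienyne (hydrozirconation–carbonylation).
- Both alkynes ⇐ Zweifel coupling of one chiral secondary boronic ester with either a cyclohexenyl bromide or an acyclic 2-bromo-1,6-diene.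
- Both bromides ⇐ one enyne. The only ring is closed once, early, along the natural C–C bond: the tertiary C2 cation from protonation of the isopropenyl end attacks the outer carbon of the C6 π-system (an alkyne standing in for the exo-methylene) and bromide caps C6.
- Enyne ⇐ the same boronic ester + isopropenyllithium; the boronic ester ⇐ sparteine-controlled lithiation–borylation. It supplies all four secondary methyl centres (C3, C7, C16, C20).

Assumption: the SMILES is read literally, i.e. 3R,7R,10S,13S,16R,20R in botryococcene-type numbering (used below for positions); ethyl 2,4,6-triisopropylbenzoate, (−)-sparteine, B-bromo-9-BBN and ClCH2Bpin are taken as catalogue chemicals.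

**Route**

Step 1
Reactants: 1 (4-bromobut-1-yn-1-yl)trimethylsilane
Product: 3 trimethyl[4-(4,4,5,5-tetramethyl-1,3,2-dioxaborolan-2-yl)but-1-yn-1-yl]silane, via Grignard reagent 2 (not isolated)
Conditions: Mg, THF, rt; then 2-isopropoxy-4,4,5,5-tetramethyl-1,3,2-dioxaborolane, −78 °C → rt
Reagents that add atoms: 2-isopropoxy-4,4,5,5-tetramethyl-1,3,2-dioxaborolane, CC(C)OB1OC(C)(C)C(C)(C)O1
Why: Grignard formation followed by alkoxide displacement at boron (Grignard borylation) gives the primary pinacol boronic ester; no stereocentre is involved.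

Step 2
Reactants: 3 trimethyl[4-(pinacolboryl)but-1-yn-1-yl]silane, 4 ethyl 2,4,6-triisopropylbenzoate
Product: 7 trimethyl[(5R)-5-(4,4,5,5-tetramethyl-1,3,2-dioxaborolan-2-yl)hex-1-yn-1-yl]silane, via lithiated benzoate 5 (not isolated), via boronate complex 6 (not isolated)
Conditions: 4, (−)-sparteine, s-BuLi, Et2O, −78 °C, 5 h; then 3, −78 °C, 1 h; then 35 °C, 16 h
Reagents that add atoms: none
Why: Lithiation–borylation (Hoppe–Aggarwal): sparteine-directed removal of the pro-S proton gives the (S)-carbenoid, boronate formation occurs with retention and the 1,2-metallate shift with inversion, so the boron-bearing methyl centre is set as R by the reagent.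

Step 3
Reactants: 7 boronic ester (R), 8 2-bromopropene
Product: 12 (3R)-2,3-dimethylhept-1-en-6-yne, via isopropenyllithium 9 (not isolated), via boronate complex 10 (not isolated), via silyl enyne 11 (not isolated)
Conditions: 8, t-BuLi (2 equiv), THF, −78 °C; 7, −78 °C; I2, MeOH, −78 °C; NaOMe, −78 °C → rt; aq Na2S2O3 wash; then K2CO3, MeOH, rt
Reagents that add atoms: none
Why: Zweifel olefination (iodine-triggered 1,2-migration with retention at the migrating sp3 carbon, then anti-elimination) joins the stereocentre to the isopropenyl carbon, and methanolic carbonate then cleaves the alkynyl C–Si bond.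

Step 4
Reactants: 12 (3R)-2,3-dimethylhept-1-en-6-yne
Product: 14 (4R)-1-bromo-3,3,4-trimethylcyclohex-1-ene, via tertiary bromide 13 (not isolated)
Conditions: HBr (1.0 equiv, CH2Cl2 solution), CH2Cl2, −78 °C; then ZnBr2 (20 mol %, Et2O solution), −78 → −30 °C
Reagents that add atoms: hydrogen bromide, Br
Why: Proposed new method: Markovnikov HBr addition to the isopropenyl group (far more basic than the alkyne) gives 13, whose ZnBr2-assisted ionisation regenerates the biosynthetic C2 tertiary cation; this is captured 6-endo by the terminal alkyne carbon (5-exo would need a primary vinyl cation) while bromide from the bromozincate caps C6 anti, so the ring alkene is fixed at C6=C(former methylene) and C6 carries the coupling handle; the methyl stereocentre is not a reacting atom and is kept provided ring closure outruns 1,2-hydride shift; closest known reaction types are Lewis-acid-catalysed additions of tertiary alkyl halides across alkynes to give vinyl halides and halide-terminated cation–alkyne cyclisations.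

Step 5
Reactants: 12 (3R)-2,3-dimethylhept-1-en-6-yne
Product: 16 (3R)-6-bromo-2,3-dimethylhepta-1,6-diene, via bromoalkenylborane 15 (not isolated)
Conditions: B-bromo-9-BBN, CH2Cl2, 0 °C → rt; then AcOH, 0 °C → rt
Reagents that add atoms: B-bromo-9-borabicyclo[3.3.1]nonane, BrB1C2CCCC1CCC2
Why: Haloboration: syn-bromoboration is selective for the terminal alkyne over the alkene and puts Br on the internal carbon, and protonolysis of the C–B bond gives the 2-bromo-1-alkene without touching the stereocentre.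

Step 6
Reactants: 7 boronic ester (R), 14 (4R)-1-bromo-3,3,4-trimethylcyclohex-1-ene
Product: 20 (4R)-1-[(2R)-hex-5-yn-2-yl]-3,3,4-trimethylcyclohex-1-ene, via cyclohexenyllithium 17 (not isolated), via boronate complex 18 (not isolated), via silyl alkyne 19 (not isolated)
Conditions: 14, t-BuLi (2 equiv), THF/Et2O, −78 °C; 7, −78 °C; I2, MeOH, −78 °C; NaOMe, −78 °C → rt; aq Na2S2O3 wash; then K2CO3, MeOH, rt
Reagents that add atoms: none
Why: Zweifel olefination forms the C6–C7 bond with retention at the boron-bearing carbon, so C7 is R, and the alkyne is unmasked in the same operation.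

Step 7
Reactants: 7 boronic ester (R), 16 (3R)-6-bromo-2,3-dimethylhepta-1,6-diene
Product: 24 (5R,9R)-5,9,10-trimethyl-6-methylideneundec-10-en-1-yne, via dienyllithium 21 (not isolated), via boronate complex 22 (not isolated), via silyl alkyne 23 (not isolated)
Conditions: 16, t-BuLi (2 equiv), THF/Et2O, −78 °C; 7, −78 °C; I2, MeOH, −78 °C; NaOMe, −78 °C → rt; aq Na2S2O3 wash; then K2CO3, MeOH, rt
Reagents that add atoms: none
Why: The same stereoretentive Zweifel olefination forms the C16–C17 bond and the C17 exo-methylene, giving C16 as R.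

Step 8
Reactants: 20 ring alkyne
Product: 26 (4R)-1-[(2R,5E)-6-iodo-5-methylhex-5-en-2-yl]-3,3,4-trimethylcyclohex-1-ene, via alkenylalane 25 (not isolated)
Conditions: Me3Al, Cp2ZrCl2 (20 mol %), CH2Cl2, 0 °C → rt; then I2, THF, −30 → 0 °C
Reagents that add atoms: trimethylaluminium, C[Al](C)C; iodine, II
Why: Negishi zirconium-catalysed carboalumination adds Me and Al syn across the terminal alkyne (Me on the internal carbon, the future C10) and iodinolysis with retention gives the E-iodide; the trisubstituted ring alkene is inert.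

Step 9
Reactants: 26 E-alkenyl iodide, 27 2-(chloromethyl)-4,4,5,5-tetramethyl-1,3,2-dioxaborolane
Product: 30 4,4,5,5-tetramethyl-2-{(2E,6R)-3-methyl-6-[(4R)-3,3,4-trimethylcyclohex-1-en-1-yl]hept-2-en-1-yl}-1,3,2-dioxaborolane, via alkenyllithium 28 (not isolated), via boronate complex 29 (not isolated)
Conditions: t-BuLi (2 equiv), Et2O, −78 °C; 27, −78 °C → rt
Reagents that add atoms: none
Why: Iodine–lithium exchange with retention, then Matteson homologation (1,2-shift of the alkenyl group with loss of chloride), gives the geometrically pure E-allylboronate.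

Step 10
Reactants: 24 acyclic dienyne
Product: 33 (2E,6R,10R)-6,10,11-trimethyl-7-methylidenedodeca-2,11-dienal, via alkenylzirconocene 31 (not isolated), via acylzirconocene 32 (not isolated)
Conditions: Cp2Zr(H)Cl (1.05 equiv), CH2Cl2, 0 °C → rt; CO (1 atm), rt; 1 M HCl, 0 °C
Reagents that add atoms: carbon monoxide, [C-]#[O+]
Why: Hydrozirconation is syn and terminal and much faster for the alkyne than for 1,1-disubstituted alkenes, CO inserts into the C–Zr bond, and protonolysis of the acyl complex gives the E-enal (hydrozirconation–carbonylation).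

Step 11
Reactants: 30 E-allylboronate, 33 E-enal
Product: 35 (2R,5S,6R,7E,11R,15R)-5-ethenyl-5,11,15,16-tetramethyl-12-methylidene-2-[(4R)-3,3,4-trimethylcyclohex-1-en-1-yl]heptadeca-7,16-dien-6-ol, via borate ester 34 (not isolated)
Conditions: (S)-3,3′-bis(2,4,6-triisopropylphenyl)-1,1′-binaphthyl-2,2′-diyl hydrogen phosphate (5 mol %), 4 Å molecular sieves, toluene, −30 → 0 °C; aq NaHCO3 work-up
Reagents that add atoms: none
Why: Chiral phosphoric acid-catalysed allylboration through a closed chair transition state: the E-geometry of 30 places the C9 chain anti and the methyl syn to the new hydroxyl, and the catalyst selects the aldehyde face, giving the quaternary C10 as S together with C11 as R (acid enantiomer chosen by extrapolation from the established allyl and crotyl cases).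

Step 12
Reactants: 35 bis-allylic carbinol
Product: 36 (2R,5S,6R,7E,11R,15R)-5-ethenyl-5,11,15,16-tetramethyl-12-methylidene-2-[(4R)-3,3,4-trimethylcyclohex-1-en-1-yl]heptadeca-7,16-dien-6-yl pyridine-2-carboxylate
Conditions: pyridine-2-carboxylic acid, N,N′-dicyclohexylcarbodiimide, 4-(dimethylamino)pyridine (cat.), CH2Cl2, rt
Reagents that add atoms: pyridine-2-carboxylic acid, OC(=O)c1ccccn1
Why: Steglich esterification installs the chelating picolinoxy leaving group without touching any stereocentre.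

Step 13
Reactants: 36 allylic picolinate
Product: 37 (3R,7R,10S,11E,13S,16R)-13-ethenyl-2,3,7,10,13-pentamethyl-6-methylidene-16-[(4R)-3,3,4-trimethylcyclohex-1-en-1-yl]heptadeca-1,11-diene (CNP0321027.1)
Conditions: MeMgBr (2.5 equiv), CuBr·SMe2 (30 mol %), THF, −40 → 0 °C
Reagents that add atoms: methylmagnesium bromide, C[Mg]Br
Why: Copper-catalysed anti-SN2′ allylic substitution with 1,3-chirality transfer: direct SN2 at the neopentyl C11 is blocked, the methyl enters C13 anti to the picolinate in the conformer with the C11–H inside, so the (11R)-ester gives C13 as S and the C11=C12 alkene as E, with C10 untouched.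

**Compound list**
1 | (4-bromobut-1-yn-1-yl)trimethylsilane | C[Si](C)(C)C#CCCBr | starting material
2 | [4-(trimethylsilyl)but-3-yn-1-yl]magnesium bromide | C[Si](C)(C)C#CCC[Mg]Br | intermediate
3 | trimethyl[4-(4,4,5,5-tetramethyl-1,3,2-dioxaborolan-2-yl)but-1-yn-1-yl]silane | C[Si](C)(C)C#CCCB1OC(C)(C)C(C)(C)O1 | intermediate
4 | ethyl 2,4,6-triisopropylbenzoate | CCOC(=O)c1c(C(C)C)cc(C(C)C)cc1C(C)C | starting material
5 | (1S)-1-lithioethyl 2,4,6-triisopropylbenzoate (sparteine-bound) | C[C@H]([Li])OC(=O)c1c(C(C)C)cc(C(C)C)cc1C(C)C | intermediate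
6 | lithium [(1S)-1-(2,4,6-triisopropylbenzoyloxy)ethyl][4-(trimethylsilyl)but-3-yn-1-yl](pinacolato)borate | [Li+].C[C@@H](OC(=O)c1c(C(C)C)cc(C(C)C)cc1C(C)C)[B-]1(CCC#C[Si](C)(C)C)OC(C)(C)C(C)(C)O1 | intermediate
7 | trimethyl[(5R)-5-(4,4,5,5-tetramethyl-1,3,2-dioxaborolan-2-yl)hex-1-yn-1-yl]silane | C[C@H](CCC#C[Si](C)(C)C)B1OC(C)(C)C(C)(C)O1 | intermediate
8 | 2-bromopropene | CC(Br)=C | starting material
9 | prop-1-en-2-yllithium | [Li]C(C)=C | intermediate
10 | lithium (prop-1-en-2-yl)[(2R)-6-(trimethylsilyl)hex-5-yn-2-yl](pinacolato)borate | [Li+].C=C(C)[B-]1([C@H](C)CCC#C[Si](C)(C)C)OC(C)(C)C(C)(C)O1 | intermediate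
11 | trimethyl[(5R)-5,6-dimethylhept-6-en-1-yn-1-yl]silane | C=C(C)[C@H](C)CCC#C[Si](C)(C)C | intermediate
12 | (3R)-2,3-dimethylhept-1-en-6-yne | C=C(C)[C@H](C)CCC#C | intermediate
13 | (5R)-6-bromo-5,6-dimethylhept-1-yne | CC(C)(Br)[C@H](C)CCC#C | intermediate
14 | (4R)-1-bromo-3,3,4-trimethylcyclohex-1-ene | BrC1=CC(C)(C)[C@H](C)CC1 | intermediate
15 | 9-[(1Z,5R)-2-bromo-5,6-dimethylhepta-1,6-dien-1-yl]-9-borabicyclo[3.3.1]nonane | C=C(C)[C@H](C)CC/C(Br)=C/B1C2CCCC1CCC2 | intermediate
16 | (3R)-6-bromo-2,3-dimethylhepta-1,6-diene | C=C(C)[C@H](C)CCC(Br)=C | intermediate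
17 | [(4R)-3,3,4-trimethylcyclohex-1-en-1-yl]lithium | [Li]C1=CC(C)(C)[C@H](C)CC1 | intermediate
18 | lithium [(2R)-6-(trimethylsilyl)hex-5-yn-2-yl][(4R)-3,3,4-trimethylcyclohex-1-en-1-yl](pinacolato)borate | [Li+].C[C@H](CCC#C[Si](C)(C)C)[B-]1(C2=CC(C)(C)[C@H](C)CC2)OC(C)(C)C(C)(C)O1 | intermediate
19 | trimethyl{(5R)-5-[(4R)-3,3,4-trimethylcyclohex-1-en-1-yl]hex-1-yn-1-yl}silane | C[Si](C)(C)C#CCC[C@@H](C)C1=CC(C)(C)[C@H](C)CC1 | intermediate
20 | (4R)-1-[(2R)-hex-5-yn-2-yl]-3,3,4-trimethylcyclohex-1-ene | C#CCC[C@@H](C)C1=CC(C)(C)[C@H](C)CC1 | intermediate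
21 | [(5R)-5,6-dimethylhepta-1,6-dien-2-yl]lithium | [Li]C(=C)CC[C@@H](C)C(C)=C | intermediate
22 | lithium [(5R)-5,6-dimethylhepta-1,6-dien-2-yl][(2R)-6-(trimethylsilyl)hex-5-yn-2-yl](pinacolato)borate | [Li+].C[C@H](CCC#C[Si](C)(C)C)[B-]1(C(=C)CC[C@@H](C)C(C)=C)OC(C)(C)C(C)(C)O1 | intermediate
23 | trimethyl[(5R,9R)-5,9,10-trimethyl-6-methylideneundec-10-en-1-yn-1-yl]silane | C[Si](C)(C)C#CCC[C@@H](C)C(=C)CC[C@@H](C)C(C)=C | intermediate
24 | (5R,9R)-5,9,10-trimethyl-6-methylideneundec-10-en-1-yne | C#CCC[C@@H](C)C(=C)CC[C@@H](C)C(C)=C | intermediate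
25 | dimethyl{(1E,5R)-2-methyl-5-[(4R)-3,3,4-trimethylcyclohex-1-en-1-yl]hex-1-en-1-yl}alumane | C[Al](C)/C=C(\C)CC[C@@H](C)C1=CC(C)(C)[C@H](C)CC1 | intermediate
26 | (4R)-1-[(2R,5E)-6-iodo-5-methylhex-5-en-2-yl]-3,3,4-trimethylcyclohex-1-ene | I/C=C(\C)CC[C@@H](C)C1=CC(C)(C)[C@H](C)CC1 | intermediate
27 | 2-(chloromethyl)-4,4,5,5-tetramethyl-1,3,2-dioxaborolane | ClCB1OC(C)(C)C(C)(C)O1 | starting material
28 | {(1E,5R)-2-methyl-5-[(4R)-3,3,4-trimethylcyclohex-1-en-1-yl]hex-1-en-1-yl}lithium | [Li]/C=C(\C)CC[C@@H](C)C1=CC(C)(C)[C@H](C)CC1 | intermediate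
29 | lithium (chloromethyl){(1E,5R)-2-methyl-5-[(4R)-3,3,4-trimethylcyclohex-1-en-1-yl]hex-1-en-1-yl}(pinacolato)borate | [Li+].ClC[B-]1(/C=C(\C)CC[C@@H](C)C2=CC(C)(C)[C@H](C)CC2)OC(C)(C)C(C)(C)O1 | intermediate
30 | 4,4,5,5-tetramethyl-2-{(2E,6R)-3-methyl-6-[(4R)-3,3,4-trimethylcyclohex-1-en-1-yl]hept-2-en-1-yl}-1,3,2-dioxaborolane | CC1(C)OB(C/C=C(\C)CC[C@@H](C)C2=CC(C)(C)[C@H](C)CC2)OC1(C)C | intermediate
31 | chlorobis(cyclopentadienyl)[(1E,5R,9R)-5,9,10-trimethyl-6-methylideneundeca-1,10-dien-1-yl]zirconium | Cl[Zr](C1C=CC=C1)(C1C=CC=C1)/C=C/CC[C@@H](C)C(=C)CC[C@@H](C)C(C)=C | intermediate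
32 | chlorobis(cyclopentadienyl)[(2E,6R,10R)-6,10,11-trimethyl-7-methylidenedodeca-2,11-dienoyl]zirconium | Cl[Zr](C1C=CC=C1)(C1C=CC=C1)C(=O)/C=C/CC[C@@H](C)C(=C)CC[C@@H](C)C(C)=C | intermediate
33 | (2E,6R,10R)-6,10,11-trimethyl-7-methylidenedodeca-2,11-dienal | O=C/C=C/CC[C@@H](C)C(=C)CC[C@@H](C)C(C)=C | intermediate
34 | pinacol borate ester of 35 (O–B at C6 of the heptadecadienol) | C=C[C@@](C)([C@H](OB1OC(C)(C)C(C)(C)O1)/C=C/CC[C@@H](C)C(=C)CC[C@@H](C)C(C)=C)CC[C@@H](C)C1=CC(C)(C)[C@H](C)CC1 | intermediate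
35 | (2R,5S,6R,7E,11R,15R)-5-ethenyl-5,11,15,16-tetramethyl-12-methylidene-2-[(4R)-3,3,4-trimethylcyclohex-1-en-1-yl]heptadeca-7,16-dien-6-ol | C=C[C@@](C)([C@H](O)/C=C/CC[C@@H](C)C(=C)CC[C@@H](C)C(C)=C)CC[C@@H](C)C1=CC(C)(C)[C@H](C)CC1 | intermediate
36 | pyridine-2-carboxylate ester of 35 | C=C[C@@](C)([C@H](OC(=O)c1ccccn1)/C=C/CC[C@@H](C)C(=C)CC[C@@H](C)C(C)=C)CC[C@@H](C)C1=CC(C)(C)[C@H](C)CC1 | intermediate
37 | (3R,7R,10S,11E,13S,16R)-13-ethenyl-2,3,7,10,13-pentamethyl-6-methylidene-16-[(4R)-3,3,4-trimethylcyclohex-1-en-1-yl]heptadeca-1,11-diene | C=C[C@@](C)(/C=C/[C@@H](C)CC[C@@H](C)C(=C)CC[C@@H](C)C(=C)C)CC[C@@H](C)C1=CC(C)(C)[C@H](C)CC1 | target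

**Totals and risks**
Total step count: 13. Longest linear sequence: 10 steps (1, 2, 3, 4, 6, 8, 9, 11, 12, 13).

The three steps most likely to fail:

- **Step 4 (cation–alkyne ring closure).** The tertiary cation sits next to the methyl-bearing C–H, so a 1,2-hydride shift or proton loss to the tetrasubstituted alkene can erode the configuration of 14 before the weakly nucleophilic alkyne closes the ring. The fallback sets out from 12 and returns at 14. Ozonolysis of the isopropenyl group (O3, CH2Cl2, −78 °C; Me2S) gives (3R)-3-methylhept-6-yn-2-one F1. A bromide-terminated carbonyl–alkyne cyclisation (TiBr4, CH2Cl2, −78 °C) forms the same ring bond from the activated ketone and gives (6R)-3-bromo-1,6-dimethylcyclohex-2-en-1-ol F2 as both C1 epimers. Me2TiCl2 (from Me2Zn and TiCl4, CH2Cl2, −40 → 0 °C) then replaces the tertiary allylic hydroxyl by methyl through a bromo-allyl cation, for which the hydride shift is uphill, to give 14.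

- **Step 11 (catalytic allylboration making the quaternary centre).** A γ,γ-disubstituted boronate with an enal may react slowly or with insufficient facial control.

- **Step 10 (hydrozirconation–carbonylation).** Cp2Zr(H)Cl may touch the 1,1-disubstituted alkenes, or the acyl complex may hydrolyse poorly. The fallback sets out from 24 and returns at 35. Formylation of the lithium acetylide (n-BuLi, THF, −78 °C; DMF) gives (6R,10R)-6,10,11-trimethyl-7-methylidenedodec-11-en-2-ynal F3. Allylboration with 30 under the step 11 conditions gives the propargylic alcohol F4. Hydroxyl-directed trans-reduction with NaAlH2(OCH2CH2OMe)2 (THF, 0 °C) converts the alkyne into the E-alkene of 35.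

**Further compounds**
F1 | step 4 | (3R)-3-methylhept-6-yn-2-one | CC(=O)[C@H](C)CCC#C
F2 | step 4 | (6R)-3-bromo-1,6-dimethylcyclohex-2-en-1-ol (both C1 epimers) | BrC1=CC(C)(O)[C@H](C)CC1
F3 | step 10 | (6R,10R)-6,10,11-trimethyl-7-methylidenedodec-11-en-2-ynal | O=CC#CCC[C@@H](C)C(=C)CC[C@@H](C)C(C)=C
F4 | step 10 | (2R,5S,6S,11R,15R)-5-ethenyl-5,11,15,16-tetramethyl-12-methylidene-2-[(4R)-3,3,4-trimethylcyclohex-1-en-1-yl]heptadec-16-en-7-yn-6-ol | C=C[C@@](C)([C@H](O)C#CCC[C@@H](C)C(=C)CC[C@@H](C)C(C)=C)CC[C@@H](C)C1=CC(C)(C)[C@H](C)CC1
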